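## Retrosynthetic overview

1. **C4–O.** The tiglate cis to isopropyl comes from SN2 inversion of an all-equatorial C4 alcohol. The isopropyl group comes from an isopropenyl group.
2. **C4–C5, the only ring-forming bond.** A carbonyl-ene closure joins an acyclic (Z)-4-oxo-enal to a prenyl-type alkene (an oxidised neral → isopiperitenol cyclisation). The six-membered carbocycle is the only ring built.
3. **The unit C1(=O)–C2=C3–C4HO is a masked furan.** Singlet oxygen opens a 2,3-disubstituted furan. This ring is bought, and it is opened before the carbocycle closes.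
4. **C1–C6, the key bond.** C2-metallated 3-furanmethanol acts as a masked (Z)-4-oxobut-2-enoyl anion and adds enantioselectively to the aldehyde carbon of prenal. Two C5 units give the whole p-menthane skeleton, and C6 then controls C5 and C4.

Assumption and numbering: both C5 acyl groups are read as tiglates (Tig = (E)-2-methylbut-2-enoyl); ring atoms are C1 (C=O), C2 (C–CH2O), C3 (=CH), C4 (OTig), C5 (isopropyl), C6 (OAc), so the target is 4S,5S,6R (4,5-cis, 5,6-trans), and acyclic precursors carry the same labels.

Abbreviations: TEEDA = N,N,N',N'-tetraethylethylenediamine; (−)-MIB = (2S)-3-exo-morpholinoisoborneol; TPP = tetraphenylporphyrin.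

## Route

**Step 1**
Reactants: 1 3-furanmethanol; 2 3-methylbut-2-enal (prenal)
Product: 5 (1R)-1-[3-(hydroxymethyl)furan-2-yl]-3-methylbut-2-en-1-ol, via dilithio furan 3 (not isolated), via bis(ethylzinc) furan 4 (not isolated)
Conditions: n-BuLi (2.1 equiv), TEEDA (2 equiv), t-BuOMe, 0 °C; EtZnCl (2.1 equiv), 0 °C; (−)-MIB (10 mol %), toluene, then 2, −10 °C; H2O
Reagents that add atoms: none
Why: Proposed new method: hydroxymethyl-directed C2 lithiation followed by Li-to-Zn exchange gives a 2-furyl(ethyl)zinc whose carbanionic carbon is the future C1 ketone carbon (a masked acyl anion), and the zinc aminoalkoxide of (−)-MIB binds prenal and delivers the furyl group, which transfers faster than ethyl, to the Si face of the C6 aldehyde carbon to set 6R, so two carbonyl-type carbons are joined; the closest known reaction type is the amino-alcohol-catalysed asymmetric addition of heteroaryl(ethyl)zincs (made from heteroaryllithiums, with a diamine masking LiCl) to aldehydes and enals, and the untested point is the free side-chain EtZn alkoxide, which should be as innocent as the product EtZn alkoxide that builds up in every such addition.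

**Step 2**
Reactants: 5 (R)-diol; 6 tigloyl chloride
Product: 8 {2-[(1R)-1-acetoxy-3-methylbut-2-en-1-yl]furan-3-yl}methyl (E)-2-methylbut-2-enoate, via monotiglate alcohol 7 (not isolated)
Conditions: 6 (1.05 equiv), pyridine, CH2Cl2, −20 °C; then Ac2O, DMAP (cat.), 0 °C; short plug of Et3N-deactivated SiO2, used at once
Reagents that add atoms: acetic anhydride, CC(=O)OC(C)=O
Why: Chemoselective sequential acylation, in which the unhindered primary alcohol takes the acid chloride at low temperature well before the flanked secondary carbinol (pyridine rather than Et3N avoids vinylketene deconjugation of the tiglate), and DMAP-catalysed acetylation then caps C6–OH without breaking the C6–O bond, so 6R is kept.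

**Step 3**
Reactants: 8 furan tiglate acetate
Product: 10 (2Z,5R)-5-acetoxy-7-methyl-4-oxo-3-(tigloyloxymethyl)octa-2,6-dienal, via furan endoperoxide 9 (not isolated)
Conditions: O2, TPP (1 mol %), visible light, CH2Cl2, −78 °C; Me2S, −78 → 0 °C (dark)
Reagents that add atoms: oxygen, O=O
Why: Singlet-oxygen [4+2] cycloaddition to the furan is roughly two orders of magnitude faster than the Schenck ene reaction of the acetoxy-deactivated trisubstituted alkene (the tiglate is inert), and Me2S reduction collapses the endoperoxide to the (Z)-ene-dicarbonyl, unveiling C1 as ketone and C4 as aldehyde with the ring-ready geometry and no change at C6.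

**Step 4**
Reactants: 10 (Z)-keto-enal
Product: 11 (4R,5S,6R)-6-acetoxy-4-hydroxy-5-(prop-1-en-2-yl)-2-(tigloyloxymethyl)cyclohex-2-en-1-one
Conditions: Sc(OTf)3 (10 mol %), 4 Å MS, CH2Cl2, −78 → −40 °C
Reagents that add atoms: none
Why: Intramolecular carbonyl-ene cyclisation of the neral-to-isopiperitenol and citronellal-to-isopulegol kind, in which A(1,3) strain with the methyl cis to C6 holds H6 in the alkene plane so the tethered aldehyde can reach only the alkene face anti to OAc (5,6-trans, 5S), and the Lewis-acid-bound oxygen sits pseudo-equatorial and takes H from the other methyl (4,5-trans, 4R), giving the all-equatorial product.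

**Step 5**
Reactants: 11 isopropenyl alcohol
Product: 12 (4R,5S,6R)-6-acetoxy-4-hydroxy-5-(propan-2-yl)-2-(tigloyloxymethyl)cyclohex-2-en-1-one
Conditions: H2 (1 atm), RhCl(PPh3)3 (5 mol %), benzene, rt
Reagents that add atoms: none
Why: Homogeneous hydrogenation with RhCl(PPh3)3 saturates the 1,1-disubstituted alkene and leaves the trisubstituted conjugated alkenes (ring enone, tiglate) and the allylic C–O bonds alone, as in carvone to carvotanacetone, and no stereocentre is made or touched.

**Step 6**
Reactants: 12 all-trans alcohol; 13 tiglic acid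
Product: 14 (4S,5S,6R)-6-acetoxy-5-(propan-2-yl)-4-(tigloyloxy)-2-(tigloyloxymethyl)cyclohex-2-en-1-one (CNP0218511.1)
Conditions: 13 (2 equiv), PPh3, DIAD, toluene, 0 °C → rt
Reagents that add atoms: none
Why: Mitsunobu esterification, in which the activated C4 alcohol is displaced by tiglate in an SN2 reaction with inversion (4R to 4S, now cis to isopropyl), because the electron-poor enone disfavours ionisation and SN2' attack at C2 and the equatorial leaving group has no antiperiplanar H for E2.

## Compound list

1 | 3-furanmethanol | OCc1ccoc1 | starting material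
2 | 3-methylbut-2-enal (prenal) | CC(C)=CC=O | starting material
3 | 2-lithio-3-(lithiooxymethyl)furan | [Li]OCc1ccoc1[Li] | intermediate
4 | ethyl{3-[(ethylzinciooxy)methyl]furan-2-yl}zinc | CC[Zn]OCc1ccoc1[Zn]CC | intermediate
5 | (1R)-1-[3-(hydroxymethyl)furan-2-yl]-3-methylbut-2-en-1-ol | OCc1ccoc1[C@H](O)C=C(C)C | intermediate
6 | tigloyl chloride, (E)-2-methylbut-2-enoyl chloride | C/C=C(\C)C(=O)Cl | starting material
7 | {2-[(1R)-1-hydroxy-3-methylbut-2-en-1-yl]furan-3-yl}methyl (E)-2-methylbut-2-enoate | C/C=C(\C)C(=O)OCc1ccoc1[C@H](O)C=C(C)C | intermediate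
8 | {2-[(1R)-1-acetoxy-3-methylbut-2-en-1-yl]furan-3-yl}methyl (E)-2-methylbut-2-enoate | C/C=C(\C)C(=O)OCc1ccoc1[C@H](OC(C)=O)C=C(C)C | intermediate
9 | furan endoperoxide of 8 (2,3,7-trioxabicyclo[2.2.1]hept-5-ene, both bridgehead faces, side-chain centre R) | CC(C)=C[C@@H](OC(C)=O)C12OOC(O1)C=C2COC(=O)/C(C)=C/C | intermediate
10 | (2Z,5R)-5-acetoxy-7-methyl-4-oxo-3-(tigloyloxymethyl)octa-2,6-dienal (CHO = C4, ketone = C1, CHOAc = C6) | O=C/C=C(/COC(=O)/C(C)=C/C)C(=O)[C@H](OC(C)=O)C=C(C)C | intermediate
11 | (4R,5S,6R)-6-acetoxy-4-hydroxy-5-(prop-1-en-2-yl)-2-(tigloyloxymethyl)cyclohex-2-en-1-one | C/C=C(\C)C(=O)OCC1=C[C@@H](O)[C@H](C(C)=C)[C@@H](OC(C)=O)C1=O | intermediate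
12 | (4R,5S,6R)-6-acetoxy-4-hydroxy-5-(propan-2-yl)-2-(tigloyloxymethyl)cyclohex-2-en-1-one | C/C=C(\C)C(=O)OCC1=C[C@@H](O)[C@H](C(C)C)[C@@H](OC(C)=O)C1=O | intermediate
13 | tiglic acid, (E)-2-methylbut-2-enoic acid | C/C=C(\C)C(=O)O | starting material
14 | (4S,5S,6R)-6-acetoxy-5-(propan-2-yl)-4-(tigloyloxy)-2-(tigloyloxymethyl)cyclohex-2-en-1-one | C/C=C(\C)C(=O)OCC1=C[C@H](OC(=O)/C(C)=C/C)[C@H](C(C)C)[C@@H](OC(C)=O)C1=O | target

Total step count: 6. Longest linear sequence: 6.

## Steps most likely to fail

**(a) Step 1.**
- **Risk:** The chelating side-chain alkoxide may speed up the uncatalysed addition. Lewis-acidic zinc may also ionise the furyl/allyl product alkoxide. Either effect lowers the ee.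
- **Fallback:** It sets out from 3 and comes back at 7. The dilithio furan 3 is quenched with DMF. The same masked acyl anion then takes up a formyl cation equivalent, so C1–C6 forms without a stereocentre. This gives 3-(hydroxymethyl)furan-2-carbaldehyde F1. Acylation with 6 (pyridine, CH2Cl2, −20 °C) gives (2-formylfuran-3-yl)methyl (E)-2-methylbut-2-enoate F2. C6 is then set on the C5–C6 bond instead, by a ligand-controlled Nozaki–Hiyama–Kishi alkenylation of F2 with 1-bromo-2-methylprop-1-ene (CrCl2, NiCl2 (cat.), chiral oxazoline–sulfonamide ligand chosen for Re-face attack, THF). This reaction tolerates the ester and gives alcohol 7, which is acetylated as in the second half of step 2.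

**(b) Step 4.**
- **Risk:** Compound 10 is a β,γ-unsaturated ketone with an acidic H6. Conjugation or racemisation, Z-to-E isomerisation of the ene-dicarbonyl, or poor control at C4 can all compete with the concerted ene reaction.
- **Fallback:** It sets out from 10 and comes back at 12. TiCl4 (CH2Cl2, −78 °C) drives a stepwise Prins cyclisation through the same A(1,3)-controlled conformer, and chloride captures the tertiary cation. The product is (4R,5S,6R)-6-acetoxy-5-(2-chloropropan-2-yl)-4-hydroxy-2-(tigloyloxymethyl)cyclohex-2-en-1-one F3. Radical dechlorination ((Me3Si)3SiH, AIBN, toluene, 80 °C) then gives 12 directly, so the hydrogenation is no longer needed.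

**(c) Step 6.**
- **Risk:** The alcohol is flanked by isopropyl and tiglic acid is a weak acid (pKa about 5). The displacement may therefore stall, or give way to elimination and aromatisation.
- **Fallback:** It sets out from 12 and comes back at 14. The Mitsunobu inversion is run with the much more acidic 2-(diethoxyphosphoryl)propanoic acid (PPh3, DIAD, toluene). This gives (4S,5S,6R)-6-acetoxy-4-[2-(diethoxyphosphoryl)propanoyloxy]-5-(propan-2-yl)-2-(tigloyloxymethyl)cyclohex-2-en-1-one F4. The tiglate is then built on the ring by an E-selective Horner–Wadsworth–Emmons olefination with acetaldehyde (LiCl, i-Pr2NEt, MeCN, 0 °C), giving 14.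

## Further compounds

F1 | step 1 | 3-(hydroxymethyl)furan-2-carbaldehyde | OCc1ccoc1C=O
F2 | step 1 | (2-formylfuran-3-yl)methyl (E)-2-methylbut-2-enoate | C/C=C(\C)C(=O)OCc1ccoc1C=O
F3 | step 4 | (4R,5S,6R)-6-acetoxy-5-(2-chloropropan-2-yl)-4-hydroxy-2-(tigloyloxymethyl)cyclohex-2-en-1-one | C/C=C(\C)C(=O)OCC1=C[C@@H](O)[C@H](C(C)(C)Cl)[C@@H](OC(C)=O)C1=O
F4 | step 6 | (4S,5S,6R)-6-acetoxy-4-[2-(diethoxyphosphoryl)propanoyloxy]-5-(propan-2-yl)-2-(tigloyloxymethyl)cyclohex-2-en-1-one, both epimers at the phosphonate carbon | C/C=C(\C)C(=O)OCC1=C[C@H](OC(=O)C(C)P(=O)(OCC)OCC)[C@H](C(C)C)[C@@H](OC(C)=O)C1=O
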